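The route rests on cutting the O1–C2 ether bond of the dihydropyran ring, between the phenolic oxygen and the gem-dimethyl carbon. The O1–C2(CH3)2–C3H(OH)–C4H2 unit fused to the aromatic ring is an oxidised prenyl group, and its C3 hydroxyl next to the O1–C2 bond is the imprint of an epoxide. The key step therefore copies the presumed biosynthesis: acid-catalysed 6-endo opening of an (S)-configured 3,3-dimethyloxirane by the neighbouring phenol. In one operation it closes the pyran ring and carries the epoxide configuration unchanged into C3. The precursor is 2-hydroxy-4-methoxyacetophenone bearing the (S)-(3,3-dimethyloxiran-2-yl)methyl group at C3, made by asymmetric epoxidation. The chalcone arm is attached last by Claisen–Schmidt condensation.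

Key step: step 4

Remark: the carbinol carbon of the target is read as (S) (C3 of the chroman), and the L-fructose-derived enantiomer of the Shi ketone is taken as an available reagent (commercial, or prepared from L-sorbose).

Step 1
Reactants: 1 2,4-dihydroxyacetophenone; 2 prenyl bromide (1-bromo-3-methylbut-2-ene)
Product: 3 1-[2,4-dihydroxy-3-(3-methylbut-2-en-1-yl)phenyl]ethan-1-one
Conditions: KOH (10% aq.), 0 °C → rt; chromatography
Reagents that add atoms: none
Why: Direct C-prenylation of a resorcinol-type phenolate, in which water solvates the oxygens and the ambident anion should alkylate by SN2 at C3, the ring carbon ortho to both oxygens, with the 5-prenyl and O-prenyl isomers removed by chromatography.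

Step 2
Reactants: 3 1-[2,4-dihydroxy-3-(3-methylbut-2-en-1-yl)phenyl]ethan-1-one
Product: 4 1-[2-hydroxy-4-methoxy-3-(3-methylbut-2-en-1-yl)phenyl]ethan-1-one
Conditions: MeI (1.1 equiv), K2CO3 (1.1 equiv), acetone, rt
Reagents that add atoms: iodomethane (MeI), CI
Why: Williamson ether synthesis, selective because the 4-OH is the more acidic, unchelated phenol while the 2-OH is held in a hydrogen bond to the acetyl carbonyl.

Step 3
Reactants: 4 1-[2-hydroxy-4-methoxy-3-(3-methylbut-2-en-1-yl)phenyl]ethan-1-one
Product: 5 1-(3-{[(2S)-3,3-dimethyloxiran-2-yl]methyl}-2-hydroxy-4-methoxyphenyl)ethan-1-one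
Conditions: ent-Shi ketone (L-fructose-derived, 1.0 equiv in portions), Oxone (1.5 equiv), NaHCO3 (pH 7.5–8), MeCN–aq. Na2EDTA, 0 °C
Reagents that add atoms: Oxone (potassium peroxymonosulfate), OOS(=O)(=O)[O-].[K+]
Why: Shi asymmetric epoxidation, in which the chiral dioxirane formed from the L-configured ketone and Oxone transfers oxygen to the electron-rich trisubstituted alkene through a spiro transition state and sets the (S) centre by reagent control (the D-fructose ketone gives the R series with R–CH2–CH=CMe2 alkenes), while the near-neutral pH keeps the chelated phenol protonated so that it should neither open the epoxide nor suffer Dakin-type oxidation.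

Step 4
Reactants: 5 1-(3-{[(2S)-3,3-dimethyloxiran-2-yl]methyl}-2-hydroxy-4-methoxyphenyl)ethan-1-one
Product: 6 1-[(3S)-3-hydroxy-5-methoxy-2,2-dimethyl-3,4-dihydro-2H-chromen-8-yl]ethan-1-one
Conditions: CSA (10 mol%), CH2Cl2, −20 → 0 °C
Reagents that add atoms: none
Why: CSA protonates the oxirane oxygen and the C–O bond to the gem-dimethyl carbon, the only position that can bear tertiary carbocation character, lengthens; the phenolic oxygen attacks this carbon in a borderline SN1/SN2 (Markovnikov) opening and then loses its proton, which regenerates the acid. The closest known reaction type is the acid-catalysed endo-selective opening of trisubstituted epoxides by a tethered hydroxyl group, as in the cyclisation of epoxidised o-prenylphenols to 2,2-dimethylchroman-3-ols. The dihydropyran ring closes in the 6-endo-tet mode. No new stereocentre is created: the bond that breaks sits at the achiral CMe2 carbon, the C–O bond of the carbinol carbon is never touched, and the (S) configuration of the epoxide therefore reappears unchanged at C3. The step needs 6-endo over 5-exo regioselectivity (attack at the secondary carbon would give a 2-(2-hydroxypropan-2-yl)-2,3-dihydrobenzofuran); this is secured by the gem-dimethyl group, which localises the positive charge, and by the weak, carbonyl-chelated neutral phenol, which disfavours the SN2-type 5-exo path typical of phenoxides. The methyl ether at C4 leaves the C2 hydroxyl as the only oxygen that can close the ring.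

Step 5
Reactants: 6 1-[(3S)-3-hydroxy-5-methoxy-2,2-dimethyl-3,4-dihydro-2H-chromen-8-yl]ethan-1-one; 7 4-hydroxybenzaldehyde
Product: 8 (2E)-1-[(3S)-3-hydroxy-5-methoxy-2,2-dimethyl-3,4-dihydro-2H-chromen-8-yl]-3-(4-hydroxyphenyl)prop-2-en-1-one
Conditions: KOH (50% aq., excess), EtOH, rt → 40 °C; then aq. HCl to pH 5
Reagents that add atoms: none
Why: Claisen–Schmidt (crossed aldol) condensation, in which the methyl ketone is the only enolisable partner and E1cB loss of water from the aldol should give the conjugated (E)-enone under thermodynamic control, while the C3 carbinol, remote from any carbonyl, cannot epimerise.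

Compound list
1 | 2,4-dihydroxyacetophenone | CC(=O)c1ccc(O)cc1O | starting material
2 | prenyl bromide (1-bromo-3-methylbut-2-ene) | CC(C)=CCBr | starting material
3 | 1-[2,4-dihydroxy-3-(3-methylbut-2-en-1-yl)phenyl]ethan-1-one | CC(=O)c1ccc(O)c(CC=C(C)C)c1O | intermediate
4 | 1-[2-hydroxy-4-methoxy-3-(3-methylbut-2-en-1-yl)phenyl]ethan-1-one | CC(=O)c1ccc(OC)c(CC=C(C)C)c1O | intermediate
5 | 1-(3-{[(2S)-3,3-dimethyloxiran-2-yl]methyl}-2-hydroxy-4-methoxyphenyl)ethan-1-one | CC(=O)c1ccc(OC)c(C[C@@H]2OC2(C)C)c1O | intermediate
6 | 1-[(3S)-3-hydroxy-5-methoxy-2,2-dimethyl-3,4-dihydro-2H-chromen-8-yl]ethan-1-one | COc1ccc(C(C)=O)c2c1C[C@H](O)C(C)(C)O2 | intermediate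
7 | 4-hydroxybenzaldehyde | O=Cc1ccc(O)cc1 | starting material
8 | (2E)-1-[(3S)-3-hydroxy-5-methoxy-2,2-dimethyl-3,4-dihydro-2H-chromen-8-yl]-3-(4-hydroxyphenyl)prop-2-en-1-one | COc1ccc(C(=O)/C=C/c2ccc(O)cc2)c2c1C[C@H](O)C(C)(C)O2 | target

Total step count: 5
Longest linear sequence: 5 steps (from 1)

Steps most likely to fail

Step 4 (key step): the phenol may attack the secondary epoxide carbon in the 5-exo mode, or the protonated epoxide may rearrange by hydride shift before it is trapped. The fallback sets out from 4 and comes back at 6, replacing steps 3 and 4. Dehydrogenative cyclisation of 4 with DDQ (benzene, reflux; o-quinone methide, then oxa-6π electrocyclisation) should give the chromene 1-(5-methoxy-2,2-dimethyl-2H-chromen-8-yl)ethan-1-one F1. Jacobsen–Katsuki epoxidation with the (S,S)-Mn(salen) catalyst (NaOCl, 4-phenylpyridine N-oxide, CH2Cl2, 0 °C) should give (3S,4S)-8-acetyl-3,4-epoxy-5-methoxy-2,2-dimethylchroman F2. Hydrogenolysis of the benzylic C4–O bond (H2, Pd/C, EtOAc, rt) should then give 6, with the C3–O bond untouched.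

Step 3: partial ionisation of the free phenol may trigger premature base-mediated 5-exo opening of the new epoxide or oxidation of the hydroxyaryl ketone, and the near-neutral protocol may give incomplete conversion or eroded enantioselectivity. The fallback sets out from 4 and comes back at 5. Benzylation (BnBr, K2CO3, DMF, 60 °C) should give 1-[2-(benzyloxy)-4-methoxy-3-(3-methylbut-2-en-1-yl)phenyl]ethan-1-one F3. Shi epoxidation under the standard catalytic protocol (ent-Shi ketone 30 mol%, Oxone, K2CO3, pH 10.5, MeCN/DMM–buffer, 0 °C) should give 1-(2-(benzyloxy)-3-{[(2S)-3,3-dimethyloxiran-2-yl]methyl}-4-methoxyphenyl)ethan-1-one F4. Hydrogenolysis (H2, Pd/C, EtOAc, rt) should free the phenol under neutral conditions and give 5.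

Step 1: alkylation may occur at oxygen, at C5 or twice, so that little of the 3-prenyl isomer is obtained. The fallback sets out from 1 and comes back at 3. O-Allylation of the unchelated 4-OH (allyl bromide, K2CO3, acetone, reflux) should give 1-[2-hydroxy-4-(prop-2-en-1-yloxy)phenyl]ethan-1-one F5. Aromatic Claisen rearrangement (N,N-diethylaniline, 200 °C), directed to C3 by the bond fixation of the chelated ring, should give 1-[2,4-dihydroxy-3-(prop-2-en-1-yl)phenyl]ethan-1-one F6. Cross-metathesis with 2-methylbut-2-ene (Grubbs II, CH2Cl2, 40 °C) should turn the allyl into the prenyl group and give 3.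

Further compounds
F1 | step 4 | 1-(5-methoxy-2,2-dimethyl-2H-chromen-8-yl)ethan-1-one | COc1ccc(C(C)=O)c2c1C=CC(C)(C)O2
F2 | step 4 | (3S,4S)-8-acetyl-3,4-epoxy-5-methoxy-2,2-dimethylchroman | COc1ccc(C(C)=O)c2c1[C@@H]1O[C@@H]1C(C)(C)O2
F3 | step 3 | 1-[2-(benzyloxy)-4-methoxy-3-(3-methylbut-2-en-1-yl)phenyl]ethan-1-one | CC(=O)c1ccc(OC)c(CC=C(C)C)c1OCc1ccccc1
F4 | step 3 | 1-(2-(benzyloxy)-3-{[(2S)-3,3-dimethyloxiran-2-yl]methyl}-4-methoxyphenyl)ethan-1-one | CC(=O)c1ccc(OC)c(C[C@@H]2OC2(C)C)c1OCc1ccccc1
F5 | step 1 | 1-[2-hydroxy-4-(prop-2-en-1-yloxy)phenyl]ethan-1-one | CC(=O)c1ccc(OCC=C)cc1O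
F6 | step 1 | 1-[2,4-dihydroxy-3-(prop-2-en-1-yl)phenyl]ethan-1-one | CC(=O)c1ccc(O)c(CC=C)c1O
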